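The runs stem from a simulated flask on assumed constants; the scatter is artificial.

Alpha's activator charge was 15.0 mM, and one for one it could not remove 17.8 mM of substrate, yet that much had gone by 0.833 min. So substrate has a second route, and I asked whether oak's slow feed keeps substrate low.

| flask | substrate | activator | remark | time |
|---|---|---|---|---|
| delta | 20 mM | 1.5 equiv | run made earlier |  |
| alpha | 20 mM | 0.75 equiv | run made earlier |  |
| zeta | 20 mM | 1.1 equiv | run made earlier |  |
| maple | 20 mM | 1.50 equiv (fed, over 1.0 min) | all else is in the flask from the start; the feed brings no volume worth counting | 12 min |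
| birch | 20 mM | 1.50 equiv (fed, over 10 min) | all else is in the flask from the start; the feed brings no volume worth counting | 12 min |
| elm | 20 mM | 1.50 equiv | everything together at the start | 12 min |
| oak | 20 mM (fed, over 10 min) | 1.50 equiv | all else is in the flask from the start; the feed brings no volume worth counting | 12 min |

| run | time / min | ring / % | substrate / % |
|---|---|---|---|
| delta | 1.00 | 40.1 | 0.4 |
| delta | 2.00 | 34.1 | 0.7 |
| delta | 3.00 | 27.6 | 0 |
| delta | 6.00 | 17.8 | 0.2 |
| delta | 12.0 | 10.0 | 0 |
| alpha | 0.833 | 22.6 | 11.1 |
| alpha | 2.50 | 21.6 | 4.2 |
| alpha | 4.00 | 16.4 | 0.6 |
| alpha | 6.00 | 13.4 | 1.1 |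
| alpha | 10.0 | 9.7 | 0.6 |
| zeta | 2.00 | 30.9 | 0 |
| zeta | 4.00 | 18.8 | 0.5 |
| zeta | 6.00 | 14.5 | 1.0 |
| zeta | 8.00 | 11.2 | 0.5 |
| zeta | 10.0 | 10.2 | 0.7 |

(readings scatter by 1 percentage point)

- the earlier runs were read with a standard deviation of 1 percentage point

- which flask leads in amount of ring, in percent of the substrate charged ("all alike" within 1.5 percentage points) (maple / birch / elm / oak / all alike)
- how much ring is there at the end, in percent of the substrate charged: maple
- how much ring is there at the end, in percent of the substrate charged: birch
- how much ring is there at the end, in percent of the substrate charged: elm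
- how much ring is there at the end, in percent of the substrate charged: oak

I wanted the standing substrate S in oak (its steady-state level): feed rate times the lifetime of substrate. First I asked which numbers matter. Delta and zeta give no lifetime, since their first substrate readings, 0.4% and 0%, lie within 1 point of zero. Alpha's first reading matters little: 1 point on it moves the lifetime only to 0.394 min. The activator standing matters directly, if the lifetime goes inversely with it, as I assumed.

Alpha's first reading, with its scatter, gives τ = 0.379 min, the time in which substrate falls by a factor of e at that charge. At oak's 1.50 equiv, τ is half that, so S is 1.89%. But that takes the activator as untouched. Going round again, I estimated one activator used per substrate fed, so 0.500 equiv at the end of the feed, and S came to 5.68%. That is far below the whole charge elm holds at the start, so I expected oak to lead.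

The forecast also named oak, with maple 9.6%, birch 9%, elm 10% and oak 20%, on other grounds: “a steady state near 28” in ring, then decay.

Oak ended at 29.4%, against elm 11.8%, maple 9.49% and birch 8.76%, so the forecast's oak stood 9.4 points low.

    substrate + activator → activated form (k = 4.70 M⁻¹ s⁻¹)
    activated form → ring (k = 0.0430 s⁻¹)
    substrate + activated form → open dimer (k = 6.60 M⁻¹ s⁻¹)
    2 activator → homo dimer (k = 0.0190 M⁻¹ s⁻¹)
    ring ⇌ isomer of the product (K = 3.70, k = 0.00480 s⁻¹)

Oak's substrate at 10.0 min was 5.17% against my 5.68%, but its activator was 17.7% of charge, not my 33.3%. In oak's neighbour with 0.600 equiv of activator, τ gives 4.74% if that whole charge stands, but that flask's activator ended at 0% and 34.3% of substrate stood. In oak at 5.08 min, activated form went to ring 15 times as fast as to open dimer. Open dimer ended at 12.9% in oak, against 47.3% in elm.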